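**Retrosynthetic overview**

1. Feature: ring A (C1–C6) is a 4-hydroxy-3-methoxyphenyl ring bonded through C1 to the carbinol carbon C7. Its six carbons are cut into a C2–C5 unit (a 1-dimethylamino-2-methoxy-3-silyloxybutadiene) and a C1/C6 unit (a terminal alkyne whose activating carbonyl is C7).
2. Target ⇐ tris-silylated threo alcohol ⇐ C7 aryl ketone, by hydride delivery under Felkin–Anh control from C8, then desilylation.
3. C7 aryl ketone ⇐ terminal ynone + aminosiloxydiene, by Diels–Alder reaction and loss of Me2NH, forming C1–C2 and C5–C6.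
4. Ynone ⇐ Weinreb amide ⇐ Mitsunobu union (C8–O4′ bond, inversion) of silylated methyl (R)-glycerate with silylated sinapyl alcohol (from syringaldehyde); diene ⇐ methoxyacetone.
5. Ring order: ring B is bought with syringaldehyde; ring A is the only ring formed, in the key step.

Key step: step 11

Assumption: methoxyacetone is taken to condense with the amide acetal at its methoxy-bearing methylene, the more acidic α-position, as α-alkoxy and α-aryloxy ketones generally do. Numbering: ring A C1–C6, chain C7–C9, ring B primed.

**Route**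

Step 1
Reactants: 1 syringaldehyde
Product: 2 ethyl (E)-3-(4-hydroxy-3,5-dimethoxyphenyl)prop-2-enoate (ethyl sinapate)
Conditions: Ph3P=CHCO2Et, toluene, 90 °C
Reagents that add atoms: (ethoxycarbonylmethylene)triphenylphosphorane, CCOC(=O)C=P(c1ccccc1)(c1ccccc1)c1ccccc1
Why: Wittig olefination with a stabilized ylide tolerates the free phenol and should give the (E)-cinnamate.

Step 2
Reactants: 2 ethyl sinapate
Product: 3 sinapyl alcohol, 4-[(E)-3-hydroxyprop-1-enyl]-2,6-dimethoxyphenol
Conditions: i-Bu2AlH (excess), toluene, 0 °C; aq. potassium sodium tartrate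
Reagents that add atoms: none
Why: Ester reduction with i-Bu2AlH is a 1,2-reduction of the conjugated ester to the allylic alcohol that leaves the styrenyl double bond alone, one further equivalent being consumed by the phenol.

Step 3
Reactants: 3 sinapyl alcohol
Product: 4 4-[(E)-3-(tert-butyldimethylsilyloxy)prop-1-enyl]-2,6-dimethoxyphenol
Conditions: TBSCl (1.05 equiv), imidazole, DMF, 0 °C
Reagents that add atoms: tert-butyldimethylsilyl chloride, CC(C)(C)[Si](C)(C)Cl
Why: Chemoselective silylation, in which the primary allylic hydroxyl should react faster than the phenol flanked by two ortho-methoxy groups when one equivalent of silyl chloride is used cold.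

Step 4
Reactants: 5 methyl (4R)-2,2-dimethyl-1,3-dioxolane-4-carboxylate
Product: 6 methyl (2R)-2,3-dihydroxypropanoate
Conditions: Dowex 50WX8 (H+ form), MeOH, rt; filter, concentrate
Reagents that add atoms: none
Why: Acid-catalysed transacetalization in methanol removes the isopropylidene group as 2,2-dimethoxypropane without touching the methyl ester or the stereocenter.

Step 5
Reactants: 6 methyl (2R)-2,3-dihydroxypropanoate
Product: 7 methyl (2R)-3-(tert-butyldimethylsilyloxy)-2-hydroxypropanoate
Conditions: TBSCl (1.05 equiv), imidazole, CH2Cl2, 0 °C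
Reagents that add atoms: tert-butyldimethylsilyl chloride, CC(C)(C)[Si](C)(C)Cl
Why: Selective silylation of the primary hydroxyl over the more hindered secondary α-hydroxyl of the glycerate.

Step 6
Reactants: 4 4-[(E)-3-(tert-butyldimethylsilyloxy)prop-1-enyl]-2,6-dimethoxyphenol; 7 methyl (2R)-3-(tert-butyldimethylsilyloxy)-2-hydroxypropanoate
Product: 8 methyl (2S)-3-(tert-butyldimethylsilyloxy)-2-{4-[(E)-3-(tert-butyldimethylsilyloxy)prop-1-enyl]-2,6-dimethoxyphenoxy}propanoate
Conditions: PPh3, DIAD, THF, 0 °C → rt
Reagents that add atoms: none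
Why: Mitsunobu etherification, in which the phenol oxygen (O4′) displaces the activated α-hydroxyl of the ester in an SN2 step with inversion, turning the (R)-carbinol into the (S)-aryl ether and so setting C8.

Step 7
Reactants: 8 methyl (2S)-3-(tert-butyldimethylsilyloxy)-2-{4-[(E)-3-(tert-butyldimethylsilyloxy)prop-1-enyl]-2,6-dimethoxyphenoxy}propanoate
Product: 9 (2S)-3-(tert-butyldimethylsilyloxy)-2-{4-[(E)-3-(tert-butyldimethylsilyloxy)prop-1-enyl]-2,6-dimethoxyphenoxy}-N-methoxy-N-methylpropanamide
Conditions: MeNH(OMe)·HCl, i-PrMgCl, THF, −20 °C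
Reagents that add atoms: N,O-dimethylhydroxylamine hydrochloride, CNOC.Cl
Why: Weinreb amidation of the methyl ester by the chloromagnesium amide made in the flask is fast at −20 °C, where the α-aryloxy stereocenter should not epimerize.

Step 8
Reactants: 9 the Weinreb amide
Product: 10 (4S)-5-(tert-butyldimethylsilyloxy)-4-{4-[(E)-3-(tert-butyldimethylsilyloxy)prop-1-enyl]-2,6-dimethoxyphenoxy}pent-1-yn-3-one
Conditions: HC≡CMgBr, THF, −20 → 0 °C; inverse quench into cold 10% aq. citric acid; used promptly
Reagents that add atoms: ethynylmagnesium bromide, C#C[Mg]Br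
Why: Weinreb ketone synthesis, in which the Grignard reagent adds once to give a stable magnesium chelate that collapses to the ynone only on quench, while the acidic inverse quench keeps the liberated N,O-dimethylhydroxylamine protonated so that it cannot add to the ynone.

Step 9
Reactants: 11 methoxyacetone
Product: 12 (3Z)-4-(dimethylamino)-3-methoxybut-3-en-2-one
Conditions: Me2NCH(OMe)2 (neat), 100 °C, MeOH distilled off
Reagents that add atoms: N,N-dimethylformamide dimethyl acetal, COC(OC)N(C)C
Why: Enaminone formation by condensation of the amide acetal at the methoxy-bearing methylene should give the push–pull olefin with the amino group trans to the acetyl group.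

Step 10
Reactants: 12 (3Z)-4-(dimethylamino)-3-methoxybut-3-en-2-one
Product: 14 (1Z)-3-(tert-butyldimethylsilyloxy)-1-(dimethylamino)-2-methoxybuta-1,3-diene (amino group trans to C3), via potassium dienolate 13 (not isolated)
Conditions: KN(SiMe3)2, THF, −78 °C; then TBSCl, −78 °C → rt; filtration under argon, distillation under reduced pressure
Reagents that add atoms: tert-butyldimethylsilyl chloride, CC(C)(C)[Si](C)(C)Cl
Why: Kinetic deprotonation of the only enolizable position (the acetyl CH3) and O-silylation of the cross-conjugated enolate, the standard preparation of 1-amino-3-siloxybutadienes, should keep the enamine geometry.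

Step 11
Reactants: 10 the terminal ynone; 14 the aminosiloxydiene (1.5 equiv)
Product: 16 (2S)-3-(tert-butyldimethylsilyloxy)-1-[4-(tert-butyldimethylsilyloxy)-3-methoxyphenyl]-2-{4-[(E)-3-(tert-butyldimethylsilyloxy)prop-1-enyl]-2,6-dimethoxyphenoxy}propan-1-one, via aminocyclohexadiene cycloadduct 15 (not isolated)
Conditions: toluene, −40 → 0 °C; then AcOH (excess), 0 °C → rt
Reagents that add atoms: none
Why: The enamine nitrogen and the silyl enol ether make the CH2 terminus of the diene its nucleophilic end and the ynone is electrophilic at its terminal CH, so these two carbons join (C5–C6) while the aminated terminus joins the acyl-bearing alkyne carbon (C2–C1), giving cyclohexa-1,4-diene 15 either by a concerted asynchronous (4+2) cycloaddition or by Michael addition followed by 6-exo-trig Mannich closure onto the vinylogous iminium carbon. Acetic acid then protonates the amine and triggers 1,4-elimination of Me2NH across the ring, which aromatizes it to the aryl silyl ether with the silyloxy group para and the methoxy group meta to C7. The closest known reaction type is the Diels–Alder benzannulation of 1-amino-3-siloxy- and 1-alkoxy-3-siloxybutadienes with acetylenic ketones to give para-acylphenol derivatives. Ring A is the only ring closed, by intermolecular (4+2) annulation of the four-carbon diene with the two-carbon alkyne. No stereocenter is created and kept, because the aminated carbon of 15 becomes aromatic and C8 is a spectator. The step needs regioselectivity, which the matched polarization secures (the 2-methoxy group opposes the nitrogen only weakly and blocks attack through the enamine β-carbon), and it needs the ynone and C8 to be spared from free amine, which the low temperature, the excess of diene and release of the amine as its acetate should secure.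

Step 12
Reactants: 16 the aryl ketone
Product: 17 (1S,2S)-3-(tert-butyldimethylsilyloxy)-1-[4-(tert-butyldimethylsilyloxy)-3-methoxyphenyl]-2-{4-[(E)-3-(tert-butyldimethylsilyloxy)prop-1-enyl]-2,6-dimethoxyphenoxy}propan-1-ol
Conditions: LiBH(s-Bu)3, THF, −78 °C; then aq. NH4Cl
Reagents that add atoms: none
Why: Felkin–Anh 1,2-induction, in which the C8–OAr bond lies antiperiplanar to the incoming bulky, non-chelating hydride and the hydride passes the C8 hydrogen, should give the 7S alcohol, that is the threo (7S,8S) isomer.

Step 13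
Reactants: 17 the tris-silylated threo alcohol
Product: 18 (1S,2S)-1-(4-hydroxy-3-methoxyphenyl)-2-{4-[(E)-3-hydroxyprop-1-enyl]-2,6-dimethoxyphenoxy}propane-1,3-diol (CNP0166461.1)
Conditions: Bu4NF, AcOH, THF, 0 °C → rt
Reagents that add atoms: none
Why: Fluoride-mediated desilylation removes the two alkyl and the one aryl silyl ether, and buffering with AcOH keeps the medium from becoming basic enough to harm the p-hydroxybenzyl alcohol unit.

**Compound list**

1 | syringaldehyde (4-hydroxy-3,5-dimethoxybenzaldehyde) | COc1cc(C=O)cc(OC)c1O | starting material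
2 | ethyl (E)-3-(4-hydroxy-3,5-dimethoxyphenyl)prop-2-enoate | CCOC(=O)/C=C/c1cc(OC)c(O)c(OC)c1 | intermediate
3 | sinapyl alcohol, 4-[(E)-3-hydroxyprop-1-enyl]-2,6-dimethoxyphenol | COc1cc(/C=C/CO)cc(OC)c1O | intermediate
4 | 4-[(E)-3-(tert-butyldimethylsilyloxy)prop-1-enyl]-2,6-dimethoxyphenol | COc1cc(/C=C/CO[Si](C)(C)C(C)(C)C)cc(OC)c1O | intermediate
5 | methyl (4R)-2,2-dimethyl-1,3-dioxolane-4-carboxylate | COC(=O)[C@H]1COC(C)(C)O1 | starting material
6 | methyl (2R)-2,3-dihydroxypropanoate | COC(=O)[C@H](O)CO | intermediate
7 | methyl (2R)-3-(tert-butyldimethylsilyloxy)-2-hydroxypropanoate | COC(=O)[C@H](O)CO[Si](C)(C)C(C)(C)C | intermediate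
8 | methyl (2S)-3-(tert-butyldimethylsilyloxy)-2-{4-[(E)-3-(tert-butyldimethylsilyloxy)prop-1-enyl]-2,6-dimethoxyphenoxy}propanoate | COC(=O)[C@H](CO[Si](C)(C)C(C)(C)C)Oc1c(OC)cc(/C=C/CO[Si](C)(C)C(C)(C)C)cc1OC | intermediate
9 | (2S)-3-(tert-butyldimethylsilyloxy)-2-{4-[(E)-3-(tert-butyldimethylsilyloxy)prop-1-enyl]-2,6-dimethoxyphenoxy}-N-methoxy-N-methylpropanamide | CON(C)C(=O)[C@H](CO[Si](C)(C)C(C)(C)C)Oc1c(OC)cc(/C=C/CO[Si](C)(C)C(C)(C)C)cc1OC | intermediate
10 | (4S)-5-(tert-butyldimethylsilyloxy)-4-{4-[(E)-3-(tert-butyldimethylsilyloxy)prop-1-enyl]-2,6-dimethoxyphenoxy}pent-1-yn-3-one | C#CC(=O)[C@H](CO[Si](C)(C)C(C)(C)C)Oc1c(OC)cc(/C=C/CO[Si](C)(C)C(C)(C)C)cc1OC | intermediate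
11 | methoxyacetone (1-methoxypropan-2-one) | COCC(C)=O | starting material
12 | (3Z)-4-(dimethylamino)-3-methoxybut-3-en-2-one | CN(C)/C=C(OC)/C(C)=O | intermediate
13 | potassium (3Z)-4-(dimethylamino)-3-methoxybuta-1,3-dien-2-olate | CN(C)/C=C(OC)/C(=C)[O-].[K+] | intermediate
14 | (1Z)-3-(tert-butyldimethylsilyloxy)-1-(dimethylamino)-2-methoxybuta-1,3-diene | CN(C)/C=C(OC)/C(=C)O[Si](C)(C)C(C)(C)C | intermediate
15 | (2S)-3-(tert-butyldimethylsilyloxy)-1-[4-(tert-butyldimethylsilyloxy)-6-(dimethylamino)-5-methoxycyclohexa-1,4-dien-1-yl]-2-{4-[(E)-3-(tert-butyldimethylsilyloxy)prop-1-enyl]-2,6-dimethoxyphenoxy}propan-1-one (epimers at the aminated ring carbon) | CN(C)C1C(OC)=C(O[Si](C)(C)C(C)(C)C)CC=C1C(=O)[C@H](CO[Si](C)(C)C(C)(C)C)Oc1c(OC)cc(/C=C/CO[Si](C)(C)C(C)(C)C)cc1OC | intermediate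
16 | (2S)-3-(tert-butyldimethylsilyloxy)-1-[4-(tert-butyldimethylsilyloxy)-3-methoxyphenyl]-2-{4-[(E)-3-(tert-butyldimethylsilyloxy)prop-1-enyl]-2,6-dimethoxyphenoxy}propan-1-one | COc1cc(C(=O)[C@H](CO[Si](C)(C)C(C)(C)C)Oc2c(OC)cc(/C=C/CO[Si](C)(C)C(C)(C)C)cc2OC)ccc1O[Si](C)(C)C(C)(C)C | intermediate
17 | (1S,2S)-3-(tert-butyldimethylsilyloxy)-1-[4-(tert-butyldimethylsilyloxy)-3-methoxyphenyl]-2-{4-[(E)-3-(tert-butyldimethylsilyloxy)prop-1-enyl]-2,6-dimethoxyphenoxy}propan-1-ol | COc1cc([C@H](O)[C@H](CO[Si](C)(C)C(C)(C)C)Oc2c(OC)cc(/C=C/CO[Si](C)(C)C(C)(C)C)cc2OC)ccc1O[Si](C)(C)C(C)(C)C | intermediate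
18 | (1S,2S)-1-(4-hydroxy-3-methoxyphenyl)-2-{4-[(E)-3-hydroxyprop-1-enyl]-2,6-dimethoxyphenoxy}propane-1,3-diol | COc1cc([C@H](O)[C@H](CO)Oc2c(OC)cc(/C=C/CO)cc2OC)ccc1O | target

**Step count**

Total steps: 13. Longest linear sequence: 9 steps (steps 1, 2, 3, 6, 7, 8, 11, 12, 13).

**Steps most likely to fail**

Step 11. The 2-methoxy diene is untested, and several processes could intervene. The diene may hydrolyse or react sluggishly. Liberated dimethylamine may add to unreacted ynone. C8 may epimerize next to the ynone. The silyl enol ether may be protodesilylated before aromatization. The fallback gives up ring construction and attaches ring A ready-made to the Weinreb amide 9. Commercial 4-bromo-2-methoxyphenol would be silylated (TBSCl, imidazole, DMF) to tert-butyl(4-bromo-2-methoxyphenoxy)dimethylsilane F1. Bromine–lithium exchange (n-BuLi, THF, −78 °C) would give [4-(tert-butyldimethylsilyloxy)-3-methoxyphenyl]lithium F2. Addition of F2 to 9 at −78 °C, with a cold NH4Cl quench, should give ketone 16 directly, where the route is rejoined.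

Step 12. Facial selectivity may be poor if chelation competes with the Felkin–Anh pathway, and the basic hydride may enolize the ketone and erode C8. The fallback replaces substrate control by catalyst control. Ketone 16 would be reduced by Corey–Bakshi–Shibata reduction with (3aS)-1-methyl-3,3-diphenyltetrahydro-1H,3H-pyrrolo[1,2-c][1,3,2]oxazaborole (catalytic) and catecholborane in toluene at −78 °C, conditions that spare the styrenyl double bond. On the usual model, with ring A as the large group, the (S)-catalyst is expected to deliver the 7S alcohol 17, and this sense would be checked on a small scale. The route is rejoined at 17 and no new compound arises (F0).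

Step 6. Displacement by the hindered 2,6-dimethoxyphenol may be slow, so that elimination of the activated alcohol or alkylation of the hydrazide competes, and enantiopurity may be partly lost. The fallback separates activation from displacement. Alcohol 7 would be converted (Tf2O, 2,6-lutidine, CH2Cl2, −78 °C) into methyl (2R)-3-(tert-butyldimethylsilyloxy)-2-(trifluoromethylsulfonyloxy)propanoate F3. Phenol 4 would be converted with Cs2CO3 in MeCN into caesium 4-[(E)-3-(tert-butyldimethylsilyloxy)prop-1-enyl]-2,6-dimethoxyphenolate F4. SN2 displacement of the triflate by F4 at −20 → 0 °C should give 8 with inversion, where the route is rejoined.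

**Further compounds**

F1 | step 11 | tert-butyl(4-bromo-2-methoxyphenoxy)dimethylsilane | COc1cc(Br)ccc1O[Si](C)(C)C(C)(C)C
F2 | step 11 | [4-(tert-butyldimethylsilyloxy)-3-methoxyphenyl]lithium | [Li]c1ccc(O[Si](C)(C)C(C)(C)C)c(OC)c1
F0 | step 12 | none | none
F3 | step 6 | methyl (2R)-3-(tert-butyldimethylsilyloxy)-2-(trifluoromethylsulfonyloxy)propanoate | COC(=O)[C@H](OS(=O)(=O)C(F)(F)F)CO[Si](C)(C)C(C)(C)C
F4 | step 6 | caesium 4-[(E)-3-(tert-butyldimethylsilyloxy)prop-1-enyl]-2,6-dimethoxyphenolate | COc1cc(/C=C/CO[Si](C)(C)C(C)(C)C)cc(OC)c1[O-].[Cs+]
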